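## Retrosynthetic overview

1. Target 26 comes from ester 21 by functional-group changes only: the C7 CO2Me becomes CH3 and the C4 ketone becomes the exo acetate.
2. Key disconnection: the five-membered ring C1–C7–C6–C5–C8, with its one-carbon group on C7 next to quaternary C1, is read as a six-membered ring C1–C9–C7–C6–C5–C8 that has expelled C9. This is a photochemical Wolff contraction of the bicyclo[3.3.1]nonene diazo ketone 19, forming C1–C7.
3. 19 comes from bis-enone 15 by exo aryl conjugate addition at C6 and diazo transfer at C7. The C5 methoxyl comes from bridgehead enolate hydroxylation, and C2=C3(OMe)–C4=O from Rubottom oxidation and diosphenol methylation.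
4. The bicyclo[3.3.1]nonane comes from 2-allylcyclohexane-1,3-dione (its C2 becomes C1, its carbonyls become C8 and C9) and acrolein, by Michael addition and a desymmetrising aldol (C4–C5) that sets the absolute configuration.
5. Ring order: ring B (six-membered, purchased), then ring A (aldol, step 2), then contraction of ring B to the cyclopentane (step 12).

Key step: step 12

Labels: the target's locants are kept for all intermediates (C1 allyl bridgehead, C2=C3, C4, C5 methoxy bridgehead, C6 aryl carbon, C7, C8 one-carbon carbonyl bridge). C9 is the ring carbonyl carbon of the nonanes between C1 and C7, which ends as the C7 methyl carbon. Ring A is C1–C2–C3–C4–C5–C8. Ring B is C1–C9–C7–C6–C5–C8 before and C1–C7–C6–C5–C8 after contraction. Ar is 3,4-dimethoxyphenyl. Exo means on the ring face turned away from the other carbon bridge, endo means turned toward it.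

In step 2, the catalyst enantiomer that gives 4 as drawn is chosen by trial.

## Route

Step 1
Reactants: 1 2-allylcyclohexane-1,3-dione; 2 acrolein
Product: 3 3-(1-allyl-2,6-dioxocyclohexyl)propanal
Conditions: acrolein (1.5 equiv), H2O, rt
Reagents that add atoms: acrolein (2), C=CC=O
Why: Michael addition of the acidic 2-substituted 1,3-dione through its enol to the unhindered enal should give C-alkylation only and creates the quaternary carbon that becomes C1.

Step 2
Reactants: 3 3-(1-allyl-2,6-dioxocyclohexyl)propanal
Product: 4 bicyclo[3.3.1]nonane ketol (C1 allyl; C4 exo-hydroxyl; ketones at C8 and C9)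
Conditions: proline (30 mol%, the enantiomer that delivers ketol 4), DMSO, rt
Reagents that add atoms: none
Why: Enamine formation at one of the two enantiotopic ring carbonyls (C8) and 6-(enolendo)-exo-trig attack of C5 on the aldehyde held by the carboxylic acid hydrogen bond (proline-catalysed intramolecular aldol desymmetrisation of the Hajos–Parrish type, here with the ring ketone as donor) should close ring A and fix C1 and C5 in one absolute sense; the C4 hydroxyl is expected on the C8 side and its configuration is immaterial because C4 is oxidised in step 4.

Step 3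
Reactants: 4 bicyclo[3.3.1]nonane ketol
Product: 7 C6=C7 enone alcohol (C4 exo-hydroxyl; ketones at C8 and C9), via bis-silyl compound 5 (not isolated), via silyl ether enone 6 (not isolated)
Conditions: TMSOTf (2.5 equiv), Et3N, CH2Cl2, 0 °C; Pd(OAc)2 (1.1 equiv), MeCN, rt; citric acid, MeOH, rt
Reagents that add atoms: none
Why: Soft enolisation can place a silyl enol ether only at C7=C9 (C1 is quaternary, C5 is a bridgehead) while the C4 hydroxyl is masked as its silyl ether, Saegusa–Ito oxidation then gives the ring B enone, and mild acid frees the alcohol.

Step 4
Reactants: 7 C6=C7 enone alcohol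
Product: 8 enone trione (ketones at C4, C8 and C9; C6=C7; C5–H)
Conditions: DMP (1,1,1-triacetoxy-1,1-dihydro-1,2-benziodoxol-3(1H)-one), NaHCO3, CH2Cl2, rt
Reagents that add atoms: none
Why: Buffered periodinane oxidation of the secondary alcohol should give the C4 ketone without touching the enone or the allyl group, and the bridgehead C5–H between C4 and C8 does not enolise under these conditions.

Step 5
Reactants: 8 enone trione
Product: 11 C3 exo-hydroxy trione, via silyl enol ether 9 (not isolated), via silyloxy ketone 10 (not isolated)
Conditions: TMSOTf, Et3N, CH2Cl2, 0 °C; mCPBA (1.05 equiv), NaHCO3, CH2Cl2, −20 °C; citric acid, MeOH–H2O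
Reagents that add atoms: 3-chloroperbenzoic acid, OOC(=O)c1cccc(Cl)c1
Why: Rubottom oxidation: with ring B held as an enone the C4 ketone is the only one that can form a silyl enol ether (toward C3), this electron-rich alkene is epoxidised much faster than the allyl group, and silyl migration with acid work-up gives the acyloin (new C3 centre expected exo and removed in step 6).

Step 6
Reactants: 11 C3 exo-hydroxy trione
Product: 12 diosphenol (C2=C3(OH)–C4=O)
Conditions: DMP, CH2Cl2, rt
Reagents that add atoms: none
Why: Oxidation of the acyloin gives the 3,4-dione, which can enolise only toward C2 (C5 is a bridgehead) and should therefore settle as the single diosphenol.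

Step 7
Reactants: 12 diosphenol
Product: 13 diosphenol methyl ether (C2=C3(OMe)–C4=O; C5–H)
Conditions: Me2SO4, K2CO3, acetone, rt
Reagents that add atoms: dimethyl sulfate, COS(=O)(=O)OC
Why: O-Methylation of the acidic enol with a hard methylating agent under carbonate, conditions too mild to remove the bridgehead hydrogen, gives the methoxy enone of the target.

Step 8
Reactants: 13 diosphenol methyl ether
Product: 14 C5 bridgehead alcohol
Conditions: KHMDS, THF, −78 °C; 2-(phenylsulfonyl)-3-phenyloxaziridine, −78 °C; aq. NH4Cl
Reagents that add atoms: 2-(phenylsulfonyl)-3-phenyloxaziridine, O=S(=O)(c1ccccc1)N1OC1c1ccccc1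
Why: C5–H is now the only acidic hydrogen (α to C4=O and C8=O, vinylogous to C9=O), the bicyclo[3.3.1]nonane bridgehead can flatten enough to form the potassium enolate, and oxygen transfer from the N-sulfonyloxaziridine (enolate hydroxylation) occurs at C5 with the configuration necessarily retained.

Step 9
Reactants: 14 C5 bridgehead alcohol
Product: 15 C5 bridgehead methyl ether (bis-enone)
Conditions: MeOTf, 2,6-di-tert-butyl-4-methylpyridine, CH2Cl2, 0 °C to rt
Reagents that add atoms: methyl trifluoromethanesulfonate, COS(=O)(=O)C(F)(F)F
Why: O-Methylation with methyl triflate and a hindered pyridine base keeps the tertiary α-hydroxy diketone from forming an alkoxide, so retro-Claisen cleavage and α-ketol shift are avoided.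

Step 10
Reactants: 15 C5 bridgehead methyl ether; 16 3,4-dimethoxyphenylboronic acid
Product: 17 C6 exo-aryl ketone (C7H2; C9=O)
Conditions: 16 (3 equiv), [Rh(cod)OH]2 (3 mol%), dioxane–H2O (10:1), 50 °C
Reagents that add atoms: 3,4-dimethoxyphenylboronic acid (16), COc1ccc(B(O)O)cc1OC
Why: Rh-catalysed conjugate addition (Hayashi–Miyaura reaction) should occur only at the disubstituted C6=C7 enone, since insertion into the trisubstituted, donor-substituted C2=C3 is much slower, and the aryl group is delivered to C6 on the convex face, anti to the C5–C4 bond and away from ring A, which sets C6 with the aryl exo.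

Step 11
Reactants: 17 C6 exo-aryl ketone
Product: 19 C7 diazo ketone, via trifluoroacetyl ketone 18 (not isolated)
Conditions: LiHMDS, THF, −78 °C; CF3CO2CH2CF3, −78 °C; aq. HCl work-up; 4-acetamidobenzenesulfonyl azide, Et3N, H2O, MeCN, rt
Reagents that add atoms: 4-acetamidobenzenesulfonyl azide, CC(=O)Nc1ccc(cc1)S(=O)(=O)N=[N+]=[N-]
Why: C7 is the only enolisable carbon of 17, so kinetic deprotonation and C-trifluoroacetylation give 18, whose activated methine takes up the diazo group with loss of the trifluoroacetyl group (deacylative Regitz diazo transfer); the low temperature keeps the enolate from retro-Michael cleavage of C5–C6.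

Step 12
Reactants: 19 C7 diazo ketone
Product: 21 bicyclo[3.2.1]octene C7 endo methyl ester, via ketene 20 (not isolated)
Conditions: hν (395 nm LED), degassed MeOH, 10 °C
Reagents that add atoms: methanol, CO
Why: Excitation of the diazo n→π* band of 19, whose diazo and carbonyl groups are locked s-cis in ring B, expels N2 with concerted 1,2-shift of C1 from C9 to C7 (Wolff rearrangement), which forms the C1–C7 bond and turns C9 into the ketene carbon of 20; methanol adds to the ketene to give the ester. The closest known reaction type is the photochemical Wolff ring contraction of cyclic α-diazo ketones in bridged polycycles. The five-membered ring C1–C7–C6–C5–C8 arises by contraction of six-membered ring B through this suprafacial 1,2-alkyl shift with retention at C1, not by a cyclisation, so no ring-closing mode has to be favoured. The new stereocentre C7 is set when the ester enol is protonated: the endo face under the C2=C3 bridge is screened, so hydrogen should arrive exo and leave the ester endo, trans to the exo aryl group, which is also the more stable epimer (a cis isomer would be equilibrated with DBU). The step needs the Wolff shift to win over 1,2-hydrogen shift from C6, O–H insertion and photoreactions of the enone and ketone chromophores; the s-cis geometry, which favours the concerted path without a free carbene, and irradiation near 395 nm, where essentially only the diazo ketone absorbs, should secure this.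

Step 13
Reactants: 21 bicyclo[3.2.1]octene C7 endo methyl ester
Product: 22 triol (C7 CH2OH; C4 endo-hydroxyl; C8 hydroxyl toward the C6–C7 bridge)
Conditions: LiAlH4 (excess), THF, −40 to 0 °C; aq. Rochelle salt
Reagents that add atoms: none
Why: LiAlH4 reduces the ester and both ketones in one operation; at C4 hydride should add on the exo face, which the flat C8 carbonyl leaves open, while the endo face is screened by C6 and its hydrogen, so the C4 hydroxyl comes out endo (epimeric to the target and corrected in step 16; any exo epimer would simply be acetylated with retention there), and the C8 carbinol, expected on the side of the C6–C7 bridge because the exo aryl group blocks that face, is reoxidised in step 17.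

Step 14
Reactants: 22 triol
Product: 23 primary iodide (C7 CH2I)
Conditions: I2, PPh3, imidazole, CH2Cl2, 0 °C
Reagents that add atoms: iodine, II
Why: Phosphine–iodine activation (Garegg–Samuelsson iodination) should single out the primary hydroxyl from the two hindered secondary ones, and imidazole buffers the acid-sensitive enol ether.

Step 15
Reactants: 23 primary iodide
Product: 24 diol with C7 methyl (C4 endo-hydroxyl; C8 hydroxyl)
Conditions: LiEt3BH (5 equiv), THF, 0 °C to rt
Reagents that add atoms: none
Why: SN2 hydride displacement of the primary iodide gives the C7 methyl group; the hydroxyls are only deprotonated, the alkene and enol ether are inert, and a polar reduction avoids the 5-exo radical cyclisation onto the allyl group that a tin hydride reduction would invite.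

Step 16
Reactants: 24 diol with C7 methyl
Product: 25 C4 exo-acetate C8 alcohol
Conditions: PPh3, DIAD, AcOH, toluene, 0 °C to rt
Reagents that add atoms: acetic acid, CC(=O)O
Why: Mitsunobu reaction: the allylic C4 hydroxyl is activated as its alkoxyphosphonium salt and displaced by acetate on the open exo face with inversion, which gives the exo acetate of the target, while the C8 hydroxyl between two quaternary carbons is too hindered to be activated.

Step 17
Reactants: 25 C4 exo-acetate C8 alcohol
Product: 26 target, (1S,4S,5S,6S,7R)-1-allyl-6-(3,4-dimethoxyphenyl)-3,5-dimethoxy-7-methyl-8-oxobicyclo[3.2.1]oct-2-en-4-yl acetate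
Conditions: DMP, NaHCO3, CH2Cl2, rt
Reagents that add atoms: none
Why: Periodinane oxidation of the remaining hindered secondary alcohol should restore the C8 bridging ketone without affecting the acetate, enol ether or alkene, giving the target with C1 and C5 from step 2, C6 from step 10, C7 from step 12 and C4 from steps 13 and 16.

## Compound list

1 | 2-allylcyclohexane-1,3-dione | C=CCC1C(=O)CCCC1=O | starting material
2 | acrolein | C=CC=O | starting material
3 | 3-(1-allyl-2,6-dioxocyclohexyl)propanal | C=CCC1(CCC=O)C(=O)CCCC1=O | intermediate
4 | bicyclo[3.3.1]nonane ketol: C1 allyl, C4 exo-hydroxyl, ketones at C8 and C9 | C=CC[C@]12CC[C@H](O)[C@H](C1=O)CCC2=O | intermediate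
5 | C4 trimethylsilyl ether carrying the C7=C9 trimethylsilyl enol ether | C=CC[C@]12CC[C@H](O[Si](C)(C)C)[C@H](C1=O)CC=C2O[Si](C)(C)C | intermediate (not isolated)
6 | C4 trimethylsilyl ether of the C6=C7 enone | C=CC[C@]12CC[C@H](O[Si](C)(C)C)[C@H](C1=O)C=CC2=O | intermediate (not isolated)
7 | C6=C7 enone alcohol: C4 exo-hydroxyl, ketones at C8 and C9 | C=CC[C@]12CC[C@H](O)[C@H](C1=O)C=CC2=O | intermediate
8 | enone trione: ketones at C4, C8 and C9, C6=C7, C5–H | C=CC[C@]12CCC(=O)[C@H](C1=O)C=CC2=O | intermediate
9 | C3=C4 trimethylsilyl enol ether of 8 | C=CC[C@]12CC=C(O[Si](C)(C)C)[C@H](C1=O)C=CC2=O | intermediate (not isolated)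
10 | C3 exo-trimethylsilyloxy C4 ketone | C=CC[C@]12C[C@H](O[Si](C)(C)C)C(=O)[C@H](C1=O)C=CC2=O | intermediate (not isolated)
11 | C3 exo-hydroxy trione | C=CC[C@]12C[C@H](O)C(=O)[C@H](C1=O)C=CC2=O | intermediate
12 | diosphenol: C2=C3(OH)–C4=O, C6=C7–C9=O, C8=O | C=CC[C@]12C=C(O)C(=O)[C@H](C1=O)C=CC2=O | intermediate
13 | diosphenol methyl ether: C2=C3(OMe)–C4=O, C5–H | C=CC[C@]12C=C(OC)C(=O)[C@H](C1=O)C=CC2=O | intermediate
14 | C5 bridgehead alcohol | C=CC[C@]12C=C(OC)C(=O)[C@](O)(C1=O)C=CC2=O | intermediate
15 | C5 bridgehead methyl ether (bis-enone) | C=CC[C@]12C=C(OC)C(=O)[C@](OC)(C1=O)C=CC2=O | intermediate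
16 | 3,4-dimethoxyphenylboronic acid | COc1ccc(B(O)O)cc1OC | starting material
17 | C6 exo-aryl ketone: aryl anti to C4 on ring B, C7H2, C9=O | C=CC[C@]12C=C(OC)C(=O)[C@](OC)(C1=O)[C@H](c1ccc(OC)c(OC)c1)CC2=O | intermediate
18 | C7 trifluoroacetyl derivative of 17 (C7 epimers and enol) | C=CC[C@]12C=C(OC)C(=O)[C@](OC)(C1=O)[C@H](c1ccc(OC)c(OC)c1)C(C(=O)C(F)(F)F)C2=O | intermediate (not isolated)
19 | bicyclo[3.3.1]nonene C7 diazo trione (key-step precursor) | C=CC[C@]12C=C(OC)C(=O)[C@](OC)(C1=O)[C@H](c1ccc(OC)c(OC)c1)C(=[N+]=[N-])C2=O | intermediate
20 | ring-contracted ketene (C7=C9=O) | C=CC[C@]12C=C(OC)C(=O)[C@](OC)(C1=O)[C@H](c1ccc(OC)c(OC)c1)C2=C=O | intermediate (not isolated)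
21 | bicyclo[3.2.1]octenedione C7 endo methyl ester, trans to the exo aryl group (key-step product) | C=CC[C@]12C=C(OC)C(=O)[C@](OC)(C1=O)[C@H](c1ccc(OC)c(OC)c1)[C@H]2C(=O)OC | intermediate
22 | triol: C7 endo CH2OH, C4 endo-hydroxyl, C8 hydroxyl toward the C6–C7 bridge | C=CC[C@]12C=C(OC)[C@@H](O)[C@](OC)([C@H]1O)[C@H](c1ccc(OC)c(OC)c1)[C@H]2CO | intermediate
23 | primary iodide: C7 endo CH2I, hydroxyls as in 22 | C=CC[C@]12C=C(OC)[C@@H](O)[C@](OC)([C@H]1O)[C@H](c1ccc(OC)c(OC)c1)[C@H]2CI | intermediate
24 | diol: C7 endo methyl, C4 endo-hydroxyl, C8 hydroxyl | C=CC[C@]12C=C(OC)[C@@H](O)[C@](OC)([C@H]1O)[C@H](c1ccc(OC)c(OC)c1)[C@H]2C | intermediate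
25 | C4 exo-acetate with free C8 hydroxyl | C=CC[C@]12C=C(OC)[C@H](OC(C)=O)[C@](OC)([C@H]1O)[C@H](c1ccc(OC)c(OC)c1)[C@H]2C | intermediate
26 | (1S,4S,5S,6S,7R)-1-allyl-6-(3,4-dimethoxyphenyl)-3,5-dimethoxy-7-methyl-8-oxobicyclo[3.2.1]oct-2-en-4-yl acetate | C=CC[C@]12C=C(OC)[C@H](OC(C)=O)[C@](OC)(C1=O)[C@H](c1ccc(OC)c(OC)c1)[C@H]2C | target

## Step count and risks

Total step count: 17. Longest linear sequence: 17 steps (1 to 26).

Step 8 is the most exposed. Oxygen transfer to the congested, delocalised bridgehead enolate may be inefficient: the enolate may add to the sulfonylimine by-product or react through C7, and the tertiary alkoxide may fragment. The fallback sets out from 13. The same potassium enolate is quenched with iodine (KHMDS, THF, −78 °C, then I2), a small electrophile that reacts well with bridgehead enolates, to give the bridgehead C5 iodide F1. The C–O bond is then made by a radical path: Bu3SnH under air in toluene at rt, followed by PPh3 to reduce the hydroperoxide, converts the bridgehead radical into the alcohol. Material that is merely reduced returns as 13 and is recycled. The fallback rejoins the route at 14.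

Step 12, the key step, may suffer from nitrogen loss through a free carbene, followed by 1,2-hydrogen shift from C6 or O–H insertion into methanol, and from secondary photoreactions of the bridging ketone and the enones. The fallback sets out from 17 and needs no diazo compound and no light. Enolate bromination (LiHMDS, THF, −78 °C, then NBS) gives the C7 bromo ketone F2, with bromine equatorial on ring B and antiperiplanar to the C9–C1 bond. Quasi-Favorskii (semibenzilic) rearrangement with NaOMe in MeOH–THF at −30 °C, kept cold to limit retro-Claisen cleavage of the non-enolisable β-diketones, adds methoxide to C9 and shifts C1 to C7 with loss of bromide. Equilibration at C7 then gives the endo ester, and the fallback rejoins the route at 21.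

Step 16 may stall because the redox condensation pairs a hindered, neopentyl-type allylic carbinol with a weakly acidic pronucleophile. The alkoxyphosphonium salt may not form, or substitution may be too slow. The fallback sets out from 24 and separates activation from displacement. Selective mesylation of the C4 hydroxyl (MsCl, Et3N, CH2Cl2, −20 °C; the C8 hydroxyl is too hindered) gives the C4 endo mesylate F3. Cesium acetate with 18-crown-6 in toluene at 70 °C then displaces it with inversion on the exo face, and the fallback rejoins the route at 25.

## Further compounds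

F1 | step 8 | bridgehead C5 iodide of 13 | C=CC[C@]12C=C(OC)C(=O)[C@](I)(C1=O)C=CC2=O
F2 | step 12 | C7 bromo ketone from 17 (bromine equatorial on ring B) | C=CC[C@]12C=C(OC)C(=O)[C@](OC)(C1=O)[C@H](c1ccc(OC)c(OC)c1)[C@H](Br)C2=O
F3 | step 16 | C4 endo methanesulfonate of 24 | C=CC[C@]12C=C(OC)[C@@H](OS(C)(=O)=O)[C@](OC)([C@H]1O)[C@H](c1ccc(OC)c(OC)c1)[C@H]2C
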